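Delta was charged with more initiator than alpha, so I expected shorter chains there and set out to reckon how much shorter.

- delta: free monomer 10 mM; protic impurity 3.00 mM; initiator 0.25 mM; time 2.5 min
- alpha: free monomer 10 mM; protic impurity 3.00 mM; initiator 0.15 mM; time 2.5 min

    free monomer + initiator → living end + monomer in chains (k1 = 170 M⁻¹ s⁻¹)
    free monomer + living end → monomer in chains + living end, rate k2*[living end]*[free monomer] (k2 = 1300 M⁻¹ s⁻¹)
    monomer in chains + living end → free monomer + living end, rate k3*[living end] as long as [monomer in chains] is above zero (k3 = 2.1 s⁻¹)
    protic impurity + free monomer → quenched substrate (k4 = 38 M⁻¹ s⁻¹)

- which of the two ends with the longer chains by the average number of monomer units in a chain (chains begun, living or dead) ("neither" if they lie within 10%) (delta / alpha / neither)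
- average number of monomer units in a chain (chains begun, living or dead) at the end, delta
- average number of monomer units in a chain (chains begun, living or dead) at the end, alpha

- the average divides the monomer in chains by the number of chains begun, living and dead together
- run time (delta): 2.5 min

My first guess let every free monomer enter a chain and every initiator begin one:

average = free monomer charged / initiator charged = 40.0 in delta, 66.7 in alpha

I doubted this at once. A living end gives monomer back at a rate independent of free monomer, but it takes monomer up in proportion to free monomer. Both rates scale with the living ends, so these cancel, and net growth stops at one level of free monomer, M*, the equilibrium monomer concentration: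

M* = unzipping constant / growth constant = 2.1 s⁻¹ / 1300 M⁻¹ s⁻¹ = 1.62 mM

I froze free monomer there. But the protic impurity removes free monomer for good, one for one, and the chains pay by unzipping:

S = 10 mM − 3.00 mM − 1.62 mM = 5.38 mM

This S, the free monomer charged less the protic impurity less M*, is what I called the chain stock. Dividing it by the initiator charged gave 21.5 for delta and 35.9 for alpha.

Was there time for this? For alpha I reckoned a level of free monomer with its initiator counted as living ends and its full charge of protic impurity still present, setting the monomer given back against the monomer taken up and quenched:

living-end supply / total loss = 1.02 mM

This estimate lay below M*. Even at that level I reckoned for alpha a half-life of the protic impurity of 17.9 s and of the initiator of 4.00 s, both shorter than the run of 2.5 min, which holds 8.38 impurity half-lives. So the objection fell, and I kept my numbers.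

The forecast gave alpha, with 21.5 for delta and 35.9 for alpha, holding that “All the initiator is consumed in both runs”. The simulation gave alpha, with 21.5 for delta and 35.9 for alpha.

Monomer in chains ended at 53.9% of the charge in delta and 53.9% in alpha, which is 5.39 mM against the stock of 5.38 mM. Alpha's chains are longer because it shares that stock among fewer chains: given delta's initiator, alpha's average falls from 35.9 to 21.5. A neighbour of alpha charged with 0.75 mM of protic impurity has a stock of 7.63 mM, which reckons to 50.9 units per chain, and that flask gave 50.9.

The numbers of this flask belong to no real substance, and the outcome is calculated.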